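With the lactone carbonyl as C1, everything rests on making the C9–O bond by moving oxygen from C7 to C9 across an allyl unit. The key step exploits the 1,3-syn pair of carbinols C9/C11: only this pair can close a 1,3-dioxane ring in which nonyl, vinyl and phenyl are all equatorial. In one operation Re2O7 and PhCH(OMe)2 transpose the primary C7 hydroxyl, fix C9 from C11, mask both oxygens and leave a C7=C8 vinyl handle. The precursor is (R,E)-tetradec-2-ene-1,5-diol, whose only stereocentre (C11) comes from a resolved epoxide. C7 and C5 then follow by substrate-controlled aldol and anti reduction; the dihydropyranone ring (O, C1–C5) closes last.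

Key step: step 6

Remark: carbons keep the target numbering (C1 lactone carbonyl to C20); 4, 10, 18, 29 and all bases are taken as purchased; salen = N,N′-bis(3,5-di-tert-butylsalicylidene)cyclohexane-1,2-diaminate.

Step 1
Reactants: 1 1-undecene
Product: 2 rac-2-nonyloxirane
Conditions: mCPBA, CH2Cl2, 0 °C → rt
Reagents that add atoms: mCPBA (3-chloroperoxybenzoic acid), O=C(OO)c1cccc(Cl)c1
Why: Prilezhaev epoxidation of an unhindered terminal alkene by concerted oxygen transfer; the product is racemic on purpose because step 2 resolves it.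

Step 2
Reactants: 2 rac-2-nonyloxirane
Product: 3 (R)-2-nonyloxirane
Conditions: (R,R)-(salen)Co(OAc) (0.5 mol%), H2O (0.55 equiv), THF (minimal), 0 °C → rt; distillation
Reagents that add atoms: none
Why: Jacobsen hydrolytic kinetic resolution: the (R,R) salen complex of trivalent cobalt hydrolyses the (S)-epoxide selectively, so the unreacted (R)-epoxide carrying the future C11 stereocentre should be recovered in high enantiomeric purity.

Step 3
Reactants: 3 (R)-2-nonyloxirane; 4 2-(prop-2-yn-1-yloxy)tetrahydro-2H-pyran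
Product: 6 (5R)-1-(tetrahydro-2H-pyran-2-yloxy)tetradec-2-yn-5-ol, via lithium acetylide 5 (not isolated)
Conditions: 4, n-BuLi, THF, −78 °C; BF3·OEt2; then 3, −78 °C; then H2O
Reagents that add atoms: 4 2-(prop-2-yn-1-yloxy)tetrahydro-2H-pyran, C#CCOC1CCCCO1
Why: Yamaguchi–Hirao alkynylation: the BF3-activated epoxide is opened by the lithium acetylide in an SN2 attack at the unsubstituted carbon (C10), which forms the C9–C10 bond and leaves the C11 stereocentre untouched.

Step 4
Reactants: 6 (5R)-1-(tetrahydro-2H-pyran-2-yloxy)tetradec-2-yn-5-ol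
Product: 7 (R)-tetradec-2-yne-1,5-diol
Conditions: TsOH·H2O (cat.), MeOH, rt
Reagents that add atoms: none
Why: Acid-catalysed transacetalisation transfers the tetrahydropyranyl group to methanol under conditions that do not affect the alkyne or the secondary carbinol.

Step 5
Reactants: 7 (R)-tetradec-2-yne-1,5-diol
Product: 9 (R,E)-tetradec-2-ene-1,5-diol, via cyclic alkenylaluminate 8 (not isolated)
Conditions: NaAlH2(OCH2CH2OCH3)2, THF, 0 °C → rt; aq KNaC4H4O6
Reagents that add atoms: none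
Why: Hydroxyl-directed trans-hydroalumination of a propargylic alcohol: the C7 alkoxyaluminate delivers hydride to C8 and binds C9, and protonolysis of the C–Al bond with retention should give only the E alkene.

Step 6
Reactants: 9 (R,E)-tetradec-2-ene-1,5-diol; 10 benzaldehyde dimethyl acetal
Product: 14 (2R,4R,6R)-4-ethenyl-6-nonyl-2-phenyl-1,3-dioxane, via primary allyl perrhenate 11 (not isolated), via secondary allyl perrhenate 12 (not isolated), via syn-diol 13 (not isolated)
Conditions: Re2O7 (2.5 mol%), PhCH(OMe)2 (1.5 equiv), CH2Cl2, 0 °C → rt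
Reagents that add atoms: 10 benzaldehyde dimethyl acetal, COC(OC)c1ccccc1
Why: Re2O7 esterifies the primary C7 hydroxyl of 9 to perrhenate 11, which undergoes a reversible chair-like [3,3] oxo shift (C7–O broken, C9–O formed) to 12 and, by ester exchange, to diol 13 and its C9 epimer, all in equilibrium with 9. The closest known reaction type is the Re2O7-catalysed 1,3-transposition of δ-hydroxymethyl homoallylic alcohols with trapping as syn-1,3-diol benzylidene acetals. The 1,3-dioxane closes by perrhenic-acid-catalysed acetal exchange: the mixed acetal on one oxygen ionises to an oxocarbenium ion that the other hydroxyl captures reversibly in a 6-endo-trig mode. C9 is set under thermodynamic control by C11, because only the (9R,11R)-syn diol gives a chair dioxane with nonyl and vinyl both equatorial, and the acetal carbon is set likewise with phenyl equatorial. The step needs regioselectivity (oxygen on C9, not C7) and C9 diastereoselectivity; the free C11 hydroxyl secures both, since only the transposed secondary isomer is a 1,3-diol and acetal formation drains the whole equilibrium into the all-cis acetal 14.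

Step 7
Reactants: 14 (2R,4R,6R)-4-ethenyl-6-nonyl-2-phenyl-1,3-dioxane
Product: 16 2-[(2R,4S,6R)-6-nonyl-2-phenyl-1,3-dioxan-4-yl]ethan-1-ol, via B-alkyl-9-BBN adduct 15 (not isolated)
Conditions: 9-BBN, THF, 0 °C → rt; then NaOH, H2O2, 0 °C → rt
Reagents that add atoms: hydrogen peroxide, OO
Why: Hydroboration–oxidation: bulky 9-BBN places boron on the terminal C7 (anti-Markovnikov) and alkaline peroxide replaces it by hydroxyl; no stereocentre forms and the acetal is inert to base.

Step 8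
Reactants: 16 2-[(2R,4S,6R)-6-nonyl-2-phenyl-1,3-dioxan-4-yl]ethan-1-ol
Product: 17 2-[(2R,4R,6R)-6-nonyl-2-phenyl-1,3-dioxan-4-yl]acetaldehyde
Conditions: TEMPO (cat.), PhI(OAc)2, CH2Cl2, rt
Reagents that add atoms: none
Why: Oxoammonium (TEMPO) oxidation with PhI(OAc)2 as terminal oxidant stops at the aldehyde under nearly neutral conditions that leave the benzylidene acetal and C9 intact.

Step 9
Reactants: 18 4-hydroxybutan-2-one
Product: 19 4-[(tert-butyldimethylsilyl)oxy]butan-2-one
Conditions: TBSCl, imidazole, CH2Cl2, 0 °C → rt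
Reagents that add atoms: tert-butyldimethylsilyl chloride, CC(C)(C)[Si](C)(C)Cl
Why: Imidazole-promoted silylation of a primary alcohol; the mild base avoids dehydration of the β-hydroxy ketone.

Step 10
Reactants: 19 4-[(tert-butyldimethylsilyl)oxy]butan-2-one
Product: 21 4-[(tert-butyldimethylsilyl)oxy]-2-[(trimethylsilyl)oxy]but-1-ene, via lithium enolate 20 (not isolated)
Conditions: LiN(i-Pr)2, THF, −78 °C; Me3SiCl, −78 °C → rt
Reagents that add atoms: chlorotrimethylsilane, C[Si](C)(C)Cl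
Why: Kinetic enolisation at the methyl group followed by O-silylation gives the terminal enol silane; the enolate on this side cannot expel the β-silyloxy group.

Step 11
Reactants: 17 2-[(2R,4R,6R)-6-nonyl-2-phenyl-1,3-dioxan-4-yl]acetaldehyde; 21 4-[(tert-butyldimethylsilyl)oxy]-2-[(trimethylsilyl)oxy]but-1-ene
Product: 23 (5S)-1-[(tert-butyldimethylsilyl)oxy]-5-hydroxy-6-[(2R,4S,6R)-6-nonyl-2-phenyl-1,3-dioxan-4-yl]hexan-3-one, via difluoroboron aldolate 22 (not isolated)
Conditions: BF3·OEt2, CH2Cl2, −78 °C; then H2O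
Reagents that add atoms: 21 4-[(tert-butyldimethylsilyl)oxy]-2-[(trimethylsilyl)oxy]but-1-ene, C=C(O[Si](C)(C)C)CCO[Si](C)(C)C(C)(C)C
Why: Mukaiyama aldol through an open transition state: with non-chelating BF3 the aldehyde adopts the polar 1,3-induction conformer in which the C9–O dipole opposes the carbonyl, and the enol silane attacks the face away from the C10 ring residue, which should set C7 as the 7,9-anti (7S) carbinol.

Step 12
Reactants: 23 (5S)-1-[(tert-butyldimethylsilyl)oxy]-5-hydroxy-6-[(2R,4S,6R)-6-nonyl-2-phenyl-1,3-dioxan-4-yl]hexan-3-one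
Product: 25 (3S,5R)-1-[(tert-butyldimethylsilyl)oxy]-6-[(2R,4S,6R)-6-nonyl-2-phenyl-1,3-dioxan-4-yl]hexane-3,5-diol, via alkoxyborohydride 24 (not isolated)
Conditions: Me4NBH(OAc)3, MeCN/AcOH (1:1), −30 °C; aq KNaC4H4O6
Reagents that add atoms: none
Why: Evans–Saksena reduction: exchange of one acetate on boron for the C7 hydroxyl gives 24, which delivers hydride to the C5 ketone inside a chair transition state, so C5 should form anti to C7 (5S in target numbering).

Step 13
Reactants: 25 (3S,5R)-1-[(tert-butyldimethylsilyl)oxy]-6-[(2R,4S,6R)-6-nonyl-2-phenyl-1,3-dioxan-4-yl]hexane-3,5-diol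
Product: 26 tert-butyl{2-[(4S,6S)-2,2-dimethyl-6-{[(2R,4R,6R)-6-nonyl-2-phenyl-1,3-dioxan-4-yl]methyl}-1,3-dioxan-4-yl]ethoxy}dimethylsilane
Conditions: 2,2-dimethoxypropane, PPTS (cat.), CH2Cl2, rt
Reagents that add atoms: 2,2-dimethoxypropane, COC(C)(C)OC
Why: Acid-catalysed acetal exchange protects the anti-1,3-diol as its acetonide; PPTS at room temperature is too weak to exchange the benzylidene acetal or the primary silyl ether.

Step 14
Reactants: 26 tert-butyl{2-[(4S,6S)-2,2-dimethyl-6-{[(2R,4R,6R)-6-nonyl-2-phenyl-1,3-dioxan-4-yl]methyl}-1,3-dioxan-4-yl]ethoxy}dimethylsilane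
Product: 27 2-[(4S,6S)-2,2-dimethyl-6-{[(2R,4R,6R)-6-nonyl-2-phenyl-1,3-dioxan-4-yl]methyl}-1,3-dioxan-4-yl]ethan-1-ol
Conditions: Bu4NF, THF, 0 °C → rt
Reagents that add atoms: none
Why: Fluoride-mediated desilylation frees the C3 hydroxyl; both acetals are inert to fluoride.

Step 15
Reactants: 27 2-[(4S,6S)-2,2-dimethyl-6-{[(2R,4R,6R)-6-nonyl-2-phenyl-1,3-dioxan-4-yl]methyl}-1,3-dioxan-4-yl]ethan-1-ol
Product: 28 2-[(4R,6S)-2,2-dimethyl-6-{[(2R,4R,6R)-6-nonyl-2-phenyl-1,3-dioxan-4-yl]methyl}-1,3-dioxan-4-yl]acetaldehyde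
Conditions: TEMPO (cat.), PhI(OAc)2, CH2Cl2, rt
Reagents that add atoms: none
Why: Oxoammonium (TEMPO) oxidation of the primary alcohol to the C3 aldehyde without over-oxidation and without base that could eliminate the β-oxygen.

Step 16
Reactants: 28 2-[(4R,6S)-2,2-dimethyl-6-{[(2R,4R,6R)-6-nonyl-2-phenyl-1,3-dioxan-4-yl]methyl}-1,3-dioxan-4-yl]acetaldehyde; 29 methyl 2-[bis(2,2,2-trifluoroethoxy)phosphoryl]acetate
Product: 31 methyl (2Z)-4-[(4S,6S)-2,2-dimethyl-6-{[(2R,4R,6R)-6-nonyl-2-phenyl-1,3-dioxan-4-yl]methyl}-1,3-dioxan-4-yl]but-2-enoate, via potassium phosphonate anion 30 (not isolated)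
Conditions: 29, KN(SiMe3)2, 18-crown-6, THF, −78 °C; then 28
Reagents that add atoms: 29 methyl 2-[bis(2,2,2-trifluoroethoxy)phosphoryl]acetate, COC(=O)CP(=O)(OCC(F)(F)F)OCC(F)(F)F
Why: Still–Gennari olefination: the electron-poor trifluoroethyl phosphonate anion with a crown-separated potassium ion eliminates from the kinetic adduct before it can equilibrate, which should give the (Z)-enoate needed for ring closure.

Step 17
Reactants: 31 methyl (2Z)-4-[(4S,6S)-2,2-dimethyl-6-{[(2R,4R,6R)-6-nonyl-2-phenyl-1,3-dioxan-4-yl]methyl}-1,3-dioxan-4-yl]but-2-enoate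
Product: 33 (6S)-6-[(2S,4R,6R)-2,4,6-trihydroxypentadecyl]-5,6-dihydro-2H-pyran-2-one, via tetrahydroxy Z-ester 32 (not isolated)
Conditions: AcOH/H2O (4:1), 60 °C
Reagents that add atoms: none
Why: Acid hydrolysis of the acetonide and benzylidene acetals frees the four carbinols (32), and the Z geometry lets the C5 hydroxyl attack the ester in a 6-exo-trig lactonisation to the dihydropyranone without touching any stereocentre.

Compound list
1 | 1-undecene | C=CCCCCCCCCC | starting material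
2 | rac-2-nonyloxirane | CCCCCCCCCC1CO1 | intermediate
3 | (R)-2-nonyloxirane | CCCCCCCCC[C@@H]1CO1 | intermediate
4 | 2-(prop-2-yn-1-yloxy)tetrahydro-2H-pyran (racemic) | C#CCOC1CCCCO1 | starting material
5 | lithium acetylide of 4 (formed in the flask) | [Li]C#CCOC1CCCCO1 | intermediate
6 | (5R)-1-(tetrahydro-2H-pyran-2-yloxy)tetradec-2-yn-5-ol (both acetal epimers) | CCCCCCCCC[C@@H](O)CC#CCOC1CCCCO1 | intermediate
7 | (R)-tetradec-2-yne-1,5-diol | CCCCCCCCC[C@@H](O)CC#CCO | intermediate
8 | cyclic alkenylaluminate from trans-hydroalumination of 7 (Al on C9, ring through the C7 oxygen; C11 oxygen drawn as free OH; formed in the flask) | CCCCCCCCC[C@@H](O)C/C1=C/CO[Al-]1(OCCOC)OCCOC.[Na+] | intermediate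
9 | (R,E)-tetradec-2-ene-1,5-diol | CCCCCCCCC[C@@H](O)C/C=C/CO | intermediate
10 | benzaldehyde dimethyl acetal | COC(OC)c1ccccc1 | starting material
11 | (R,E)-5-hydroxytetradec-2-en-1-yl perrhenate (formed in the flask) | CCCCCCCCC[C@@H](O)C/C=C/CO[Re](=O)(=O)=O | intermediate
12 | (3R,5R)-5-hydroxytridec-1-en-3-yl perrhenate (formed in the flask) | CCCCCCCCC[C@@H](O)C[C@@H](O[Re](=O)(=O)=O)C=C | intermediate
13 | (3R,5R)-tridec-1-ene-3,5-diol (formed in the flask) | CCCCCCCCC[C@@H](O)C[C@@H](O)C=C | intermediate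
14 | (2R,4R,6R)-4-ethenyl-6-nonyl-2-phenyl-1,3-dioxane (all-cis) | CCCCCCCCC[C@@H]1C[C@H](C=C)O[C@H](c2ccccc2)O1 | intermediate
15 | B-alkyl-9-BBN adduct of 14: 9-{2-[6-nonyl-2-phenyl-1,3-dioxan-4-yl]ethyl}-9-borabicyclo[3.3.1]nonane, all-cis ring as in 14 (formed in the flask) | CCCCCCCCC[C@@H]1C[C@H](CCB2C3CCCC2CCC3)O[C@H](c2ccccc2)O1 | intermediate
16 | 2-[(2R,4S,6R)-6-nonyl-2-phenyl-1,3-dioxan-4-yl]ethan-1-ol | CCCCCCCCC[C@@H]1C[C@H](CCO)O[C@H](c2ccccc2)O1 | intermediate
17 | 2-[(2R,4R,6R)-6-nonyl-2-phenyl-1,3-dioxan-4-yl]acetaldehyde | CCCCCCCCC[C@@H]1C[C@H](CC=O)O[C@H](c2ccccc2)O1 | intermediate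
18 | 4-hydroxybutan-2-one | CC(=O)CCO | starting material
19 | 4-[(tert-butyldimethylsilyl)oxy]butan-2-one | CC(=O)CCO[Si](C)(C)C(C)(C)C | intermediate
20 | lithium enolate of 19 at the methyl side (formed in the flask) | [Li]OC(=C)CCO[Si](C)(C)C(C)(C)C | intermediate
21 | 4-[(tert-butyldimethylsilyl)oxy]-2-[(trimethylsilyl)oxy]but-1-ene | C=C(O[Si](C)(C)C)CCO[Si](C)(C)C(C)(C)C | intermediate
22 | difluoroboron aldolate of 23 (C7–O–BF2; formed in the flask) | CCCCCCCCC[C@@H]1C[C@H](C[C@H](OB(F)F)CC(=O)CCO[Si](C)(C)C(C)(C)C)O[C@H](c2ccccc2)O1 | intermediate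
23 | (5S)-1-[(tert-butyldimethylsilyl)oxy]-5-hydroxy-6-[(2R,4S,6R)-6-nonyl-2-phenyl-1,3-dioxan-4-yl]hexan-3-one | CCCCCCCCC[C@@H]1C[C@H](C[C@H](O)CC(=O)CCO[Si](C)(C)C(C)(C)C)O[C@H](c2ccccc2)O1 | intermediate
24 | tetramethylammonium alkoxy(diacetoxy)borohydride of 23 (boron on the C7 oxygen; formed in the flask) | CCCCCCCCC[C@@H]1C[C@H](C[C@H](O[BH-](OC(C)=O)OC(C)=O)CC(=O)CCO[Si](C)(C)C(C)(C)C)O[C@H](c2ccccc2)O1.C[N+](C)(C)C | intermediate
25 | (3S,5R)-1-[(tert-butyldimethylsilyl)oxy]-6-[(2R,4S,6R)-6-nonyl-2-phenyl-1,3-dioxan-4-yl]hexane-3,5-diol (C5/C7 anti) | CCCCCCCCC[C@@H]1C[C@H](C[C@H](O)C[C@@H](O)CCO[Si](C)(C)C(C)(C)C)O[C@H](c2ccccc2)O1 | intermediate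
26 | tert-butyl{2-[(4S,6S)-2,2-dimethyl-6-{[(2R,4R,6R)-6-nonyl-2-phenyl-1,3-dioxan-4-yl]methyl}-1,3-dioxan-4-yl]ethoxy}dimethylsilane | CCCCCCCCC[C@@H]1C[C@H](C[C@H]2C[C@H](CCO[Si](C)(C)C(C)(C)C)OC(C)(C)O2)O[C@H](c3ccccc3)O1 | intermediate
27 | 2-[(4S,6S)-2,2-dimethyl-6-{[(2R,4R,6R)-6-nonyl-2-phenyl-1,3-dioxan-4-yl]methyl}-1,3-dioxan-4-yl]ethan-1-ol | CCCCCCCCC[C@@H]1C[C@H](C[C@H]2C[C@H](CCO)OC(C)(C)O2)O[C@H](c3ccccc3)O1 | intermediate
28 | 2-[(4R,6S)-2,2-dimethyl-6-{[(2R,4R,6R)-6-nonyl-2-phenyl-1,3-dioxan-4-yl]methyl}-1,3-dioxan-4-yl]acetaldehyde | CCCCCCCCC[C@@H]1C[C@H](C[C@H]2C[C@H](CC=O)OC(C)(C)O2)O[C@H](c3ccccc3)O1 | intermediate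
29 | methyl 2-[bis(2,2,2-trifluoroethoxy)phosphoryl]acetate | COC(=O)CP(=O)(OCC(F)(F)F)OCC(F)(F)F | starting material
30 | potassium salt of the carbanion of 29 (formed in the flask) | COC(=O)[CH-]P(=O)(OCC(F)(F)F)OCC(F)(F)F.[K+] | intermediate
31 | methyl (2Z)-4-[(4S,6S)-2,2-dimethyl-6-{[(2R,4R,6R)-6-nonyl-2-phenyl-1,3-dioxan-4-yl]methyl}-1,3-dioxan-4-yl]but-2-enoate | CCCCCCCCC[C@@H]1C[C@H](C[C@H]2C[C@H](C/C=C\C(=O)OC)OC(C)(C)O2)O[C@H](c3ccccc3)O1 | intermediate
32 | methyl (2Z,5S,7R,9R,11R)-5,7,9,11-tetrahydroxyicos-2-enoate (formed in the flask) | CCCCCCCCC[C@@H](O)C[C@@H](O)C[C@H](O)C[C@@H](O)C/C=C\C(=O)OC | intermediate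
33 | (6S)-6-[(2S,4R,6R)-2,4,6-trihydroxypentadecyl]-5,6-dihydro-2H-pyran-2-one | CCCCCCCCC[C@@H](O)C[C@@H](O)C[C@H](O)C[C@@H]1CC=CC(=O)O1 | target

Total step count: 17. Longest linear sequence: 15 steps (steps 1–8 and 11–17; steps 9 and 10 build the enol silane).

Steps most likely to fail

1. Step 6. The perrhenate equilibrium may leak by ionisation of the allyl ester to dienes or cyclic ethers, or acetal exchange may be too slow to drain the C9 epimers, leaving mixtures. The fallback delivers oxygen to C9 by conjugate addition instead of transposition, using known chemistry, and sets out from epoxide 3. CuI-catalysed opening with vinylMgBr (THF, −40 → 0 °C) should give (R)-tridec-1-en-4-ol F1. Cross-metathesis with methyl acrylate (second-generation Grubbs catalyst, RuCl2(=CHPh)(PCy3)(H2IMes), CH2Cl2, 40 °C) should give methyl (R,E)-5-hydroxytetradec-2-enoate F2. Benzaldehyde with KOtBu in THF at 0 °C adds the hemiacetal alkoxide to C9 under thermodynamic control and should give methyl 2-[(2R,4R,6R)-6-nonyl-2-phenyl-1,3-dioxan-4-yl]acetate F3. Reduction with i-Bu2AlH (CH2Cl2, −78 °C) then returns to the route at aldehyde 17.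

2. Step 11. Facial selectivity may erode because the β-oxygen is locked in a ring, or BF3 may open or epimerise the benzylidene acetal and let the enol silane add to the acetal carbon. The fallback uses catalyst control without a Lewis acid and sets out from aldehyde 17 and ketone 19. Lithium enolate 20 (LiN(i-Pr)2, THF, −78 °C) is added to 17 without regard to selectivity to give the C7-epimeric aldol mixture F4. Dess–Martin periodinane converts it to 1-[(tert-butyldimethylsilyl)oxy]-6-[(2R,4R,6R)-6-nonyl-2-phenyl-1,3-dioxan-4-yl]hexane-3,5-dione F5. Noyori hydrogenation (RuCl2[(S)-BINAP], H2, EtOH) reduces both ketones under catalyst control and should give the anti diol directly, returning to the route at 25.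

3. Step 17. The robust benzylidene acetal may hydrolyse only under conditions in which the freed C7 hydroxyl adds in conjugate fashion to the unsaturated lactone, or the polyol dehydrates. The fallback exchanges that acetal before the alkene exists and sets out from 26. Hydrogenolysis (H2, Pd(OH)2/C, EtOAc) gives the C9,C11-diol F6. 2,2-Dimethoxypropane with PPTS gives the bis-acetonide silyl ether F7. Bu4NF gives the bis-acetonide primary alcohol F8, and TEMPO/PhI(OAc)2 gives the bis-acetonide aldehyde F9. Still–Gennari olefination with 29 gives the bis-acetonide (Z)-enoate F10. PPTS in MeOH or aqueous AcOH at room temperature then cleaves only acetonides and lactonises, returning to the route at target 33.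

Further compounds
F1 | step 6 | (R)-tridec-1-en-4-ol | CCCCCCCCC[C@@H](O)CC=C
F2 | step 6 | methyl (R,E)-5-hydroxytetradec-2-enoate | CCCCCCCCC[C@@H](O)C/C=C/C(=O)OC
F3 | step 6 | methyl 2-[(2R,4R,6R)-6-nonyl-2-phenyl-1,3-dioxan-4-yl]acetate | CCCCCCCCC[C@@H]1C[C@H](CC(=O)OC)O[C@H](c2ccccc2)O1
F4 | step 11 | C7-epimeric aldol mixture (23 and its C7 epimer) | CCCCCCCCC[C@@H]1C[C@H](CC(O)CC(=O)CCO[Si](C)(C)C(C)(C)C)O[C@H](c2ccccc2)O1
F5 | step 11 | 1-[(tert-butyldimethylsilyl)oxy]-6-[(2R,4R,6R)-6-nonyl-2-phenyl-1,3-dioxan-4-yl]hexane-3,5-dione | CCCCCCCCC[C@@H]1C[C@H](CC(=O)CC(=O)CCO[Si](C)(C)C(C)(C)C)O[C@H](c2ccccc2)O1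
F6 | step 17 | C9,C11-diol from 26 (C5/C7 anti acetonide and C3 silyl ether kept) | CCCCCCCCC[C@@H](O)C[C@@H](O)C[C@H]1C[C@H](CCO[Si](C)(C)C(C)(C)C)OC(C)(C)O1
F7 | step 17 | bis-acetonide silyl ether (C5/C7 anti and C9/C11 syn acetonides) | CCCCCCCCC[C@@H]1C[C@H](C[C@H]2C[C@H](CCO[Si](C)(C)C(C)(C)C)OC(C)(C)O2)OC(C)(C)O1
F8 | step 17 | bis-acetonide primary alcohol (C3 hydroxyl free) | CCCCCCCCC[C@@H]1C[C@H](C[C@H]2C[C@H](CCO)OC(C)(C)O2)OC(C)(C)O1
F9 | step 17 | bis-acetonide aldehyde (C3 formyl) | CCCCCCCCC[C@@H]1C[C@H](C[C@H]2C[C@H](CC=O)OC(C)(C)O2)OC(C)(C)O1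
F10 | step 17 | bis-acetonide methyl (Z)-enoate | CCCCCCCCC[C@@H]1C[C@H](C[C@H]2C[C@H](C/C=C\C(=O)OC)OC(C)(C)O2)OC(C)(C)O1
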